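**Retrosynthetic overview**
1. Target 11 is (2S)-6-geranyl-5,7-dihydroxy-3',4'-dimethoxyflavanone. Rings C and A are both opened in one retrosynthetic operation to the acyclic δ-hydroxy triketo tert-butyl ester 8; ring B is bought.
2. Forward, in one flask: ring C closes first (the carbinol oxygen adds to the future C8a ketone, giving a dihydropyranone), then ring A closes (C4a–C5 bond, acylketene 6π closure and aromatisation). This order fixes which oxygen becomes O1, so geranyl ends at C6 and not C8, and the C2–O bond is never broken.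
3. 8 is disconnected at C4–C4a (Claisen) into the trianion of the geranylated 3,5-dioxo ester 5 and the (S)-β-hydroxy ester 7.
4. 5 comes from tert-butyl acetoacetate (C-geranylation, then γ-acetylation). 7 comes from asymmetric transfer hydrogenation of the commercial β-keto ester 6, which sets the only stereocenter.

Assumption: "geranyl" means (2E)-3,7-dimethylocta-2,6-dien-1-yl as drawn in the target SMILES, and compounds 1, 2, 4 and 6 are taken as catalogue chemicals.

**Step 1**
Reactants: 1 tert-butyl acetoacetate; 2 geranyl bromide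
Product: 3 tert-butyl (4E)-2-acetyl-5,9-dimethyldeca-4,8-dienoate (tert-butyl 2-geranylacetoacetate; racemic at C2)
Conditions: NaH (1.05 equiv), THF, 0 °C; then 2 (0.9 equiv), 0 → 25 °C
Reagents that add atoms: none
Why: Acetoacetic ester alkylation: SN2 C-alkylation of the sodium enolate by the primary allylic bromide keeps the E-alkene, and the racemic C2 centre is irrelevant because it becomes aromatic C6 of the target.

**Step 2**
Reactants: 3 tert-butyl 2-geranylacetoacetate; 4 N-methoxy-N-methylacetamide
Product: 5 tert-butyl (4E)-5,9-dimethyl-2-(3-oxobutanoyl)deca-4,8-dienoate (tert-butyl 2-geranyl-3,5-dioxohexanoate)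
Conditions: LiN(iPr)2 (LDA, 2.2 equiv), THF, −78 → 0 °C; then 4 (1.1 equiv), −78 → 0 °C; AcOH quench
Reagents that add atoms: none
Why: Huckin–Weiler γ-acylation of a β-keto ester dianion: the terminal carbanion is the reactive site, and the Weinreb amide holds the chelated tetrahedral adduct until work-up so the acidic diketone cannot quench the dianion; no stereocenter is set.

**Step 3**
Reactants: 6 ethyl 3-(3,4-dimethoxyphenyl)-3-oxopropanoate
Product: 7 ethyl (3S)-3-(3,4-dimethoxyphenyl)-3-hydroxypropanoate
Conditions: RuCl[(S,S)-TsDPEN](p-cymene) (0.5 mol%), HCO2H/Et3N (5:2), 40 °C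
Reagents that add atoms: none
Why: Noyori–Ikariya asymmetric transfer hydrogenation of an aryl ketone: the (S,S)-TsDPEN complex delivers hydride to the face that gives the (S)-benzylic alcohol (same sense as acetophenone to (S)-1-phenylethanol), and this carbon becomes C2 of the target.

**Step 4**
Reactants: 5 tert-butyl 2-geranyl-3,5-dioxohexanoate; 7 ethyl (3S)-3-(3,4-dimethoxyphenyl)-3-hydroxypropanoate
Product: 8 tert-butyl (9S)-9-(3,4-dimethoxyphenyl)-2-[(2E)-3,7-dimethylocta-2,6-dien-1-yl]-9-hydroxy-3,5,7-trioxononanoate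
Conditions: 5 (1.5 equiv), LiN(iPr)2 (6 equiv), THF, −78 → −20 °C; then 7, −78 → 0 °C; AcOH at −78 °C, pH 7 buffer
Reagents that add atoms: none
Why: Harris-type polyanion Claisen condensation: the terminal methyl carbanion of the 3,5-dioxo ester trianion is the most nucleophilic site and acylates the ethyl ester, whose hydroxyl is masked in situ as the lithium alkoxide, so the (S)-carbinol is untouched.

**Step 5**
Reactants: 8 tert-butyl (9S)-9-aryl-2-geranyl-9-hydroxy-3,5,7-trioxononanoate
Product: 11 (2S)-6-geranyl-5,7-dihydroxy-3',4'-dimethoxyflavanone (target), via dihydropyranone keto ester 9 (not isolated), via acylketene 10 (not isolated)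
Conditions: pyridinium p-toluenesulfonate (10 mol%), toluene, 40 °C; then 2,6-lutidine (20 mol%), dilute to 0.005 M, 110 °C
Reagents that add atoms: none
Why: Proposed new method: at 40 °C the weak acid only triggers the standard cyclodehydration of a δ-hydroxy-β-diketone (the 9-OH adds to the C5 ketone and water is lost, forming ring C as dihydropyranone 9 without breaking the C–O bond of the stereocenter, so C2 stays S and this oxygen is fixed as O1); above about 100 °C the tert-butyl β-keto ester expels tert-butanol to give α-oxoketene 10, whose enol is a dienylketene (pyranone C=C, enol C=C, ketene C=C) that closes by 6π-electrocyclisation at the pyranone α-carbon and tautomerises to the phloroglucinol ring A with geranyl between the two new phenols; the closest known reactions are the acid cyclisation of 5-hydroxy-1,3-diketones to 2,3-dihydro-4H-pyran-4-ones, acylketene generation from tert-butyl acetoacetates, the dienylketene ring closure that ends the Danheiser benzannulation, and the Harris Claisen cyclisation of triketo esters to acylphloroglucinols.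

**Compound list**
1 | tert-butyl 3-oxobutanoate (tert-butyl acetoacetate) | CC(=O)CC(=O)OC(C)(C)C | starting material
2 | (2E)-1-bromo-3,7-dimethylocta-2,6-diene (geranyl bromide) | BrC/C=C(\C)CCC=C(C)C | starting material
3 | tert-butyl (4E)-2-acetyl-5,9-dimethyldeca-4,8-dienoate (racemic at C2) | CC(=O)C(C/C=C(\C)CCC=C(C)C)C(=O)OC(C)(C)C | intermediate
4 | N-methoxy-N-methylacetamide | CC(=O)N(C)OC | starting material
5 | tert-butyl (4E)-5,9-dimethyl-2-(3-oxobutanoyl)deca-4,8-dienoate (racemic at C2; keto form drawn) | CC(=O)CC(=O)C(C/C=C(\C)CCC=C(C)C)C(=O)OC(C)(C)C | intermediate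
6 | ethyl 3-(3,4-dimethoxyphenyl)-3-oxopropanoate | CCOC(=O)CC(=O)c1ccc(OC)c(OC)c1 | starting material
7 | ethyl (3S)-3-(3,4-dimethoxyphenyl)-3-hydroxypropanoate | CCOC(=O)C[C@H](O)c1ccc(OC)c(OC)c1 | intermediate
8 | tert-butyl (9S)-9-(3,4-dimethoxyphenyl)-2-[(2E)-3,7-dimethylocta-2,6-dien-1-yl]-9-hydroxy-3,5,7-trioxononanoate (C2 epimers; keto form drawn) | CC(C)(C)OC(=O)C(C/C=C(\C)CCC=C(C)C)C(=O)CC(=O)CC(=O)C[C@H](O)c1ccc(OC)c(OC)c1 | intermediate
9 | tert-butyl 4-[(2S)-2-(3,4-dimethoxyphenyl)-4-oxo-3,4-dihydro-2H-pyran-6-yl]-2-[(2E)-3,7-dimethylocta-2,6-dien-1-yl]-3-oxobutanoate (not isolated) | COc1ccc([C@@H]2CC(=O)C=C(CC(=O)C(C/C=C(\C)CCC=C(C)C)C(=O)OC(C)(C)C)O2)cc1OC | intermediate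
10 | (2S)-2-(3,4-dimethoxyphenyl)-6-[(5E)-6,10-dimethyl-2-oxo-3-(oxomethylidene)undeca-5,9-dien-1-yl]-2,3-dihydro-4H-pyran-4-one (acylketene, not isolated) | COc1ccc([C@@H]2CC(=O)C=C(CC(=O)C(C/C=C(\C)CCC=C(C)C)=C=O)O2)cc1OC | intermediate
11 | (2S)-2-(3,4-dimethoxyphenyl)-6-[(2E)-3,7-dimethylocta-2,6-dien-1-yl]-5,7-dihydroxy-2,3-dihydro-4H-chromen-4-one | COc1ccc([C@@H]2CC(=O)c3c(cc(O)c(C/C=C(\C)CCC=C(C)C)c3O)O2)cc1OC | target

**Totals**
Total steps: 5. Longest linear sequence: 4 (1 → 3 → 5 → 8 → 11, steps 1, 2, 4 and 5); step 3 supplies the second branch.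

**Three steps most likely to fail**

Step 5 is the riskiest. In the first stage the free triketone of 8 could instead close to a 4-pyranone or undergo aldol cyclisation. If heating begins before ring C is complete, the ketene is captured by an enol oxygen as a 4-hydroxy-2-pyranone. An α-substituted tert-butyl keto ester may also release its ketene sluggishly. The fallback sets out from 8 and separates the two ring closures. Only the 40 °C acid stage is run and dihydropyranone 9 is isolated. Its tert-butyl ester is cleaved without protic acid (Me3SiOTf, 2,6-lutidine, CH2Cl2, 0 °C, then water) to give 4-[(2S)-2-(3,4-dimethoxyphenyl)-4-oxo-3,4-dihydro-2H-pyran-6-yl]-2-geranyl-3-oxobutanoic acid F1. This acid is dehydrated cold with N,N'-dicyclohexylcarbodiimide (CH2Cl2, −20 → 25 °C), so that the ketene forms from a carboxyl activation instead of a thermolysis. The fallback comes back to the route at acylketene 10, which closes to 11.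

Step 4 is next. The trianion may be incompletely formed at the hindered C2 position, or may deprotonate the ester α-position of 7 instead of acylating it. The fallback sets out from 3 and moves the fragment union one acetate unit along the chain. The dianion of 3 (LiN(iPr)2, 2.2 equiv, THF, −78 °C) is added to the enol-ether-masked lactone (6S)-6-(3,4-dimethoxyphenyl)-4-methoxy-5,6-dihydro-2H-pyran-2-one F2, obtained from 3,4-dimethoxybenzaldehyde and Brassard's diene (1,3-dimethoxy-1-(trimethylsilyloxy)buta-1,3-diene) by the asymmetric hetero-Diels–Alder reaction with Ti(OiPr)4/(S)-BINOL, then CF3CO2H; the ligand enantiomer is assigned by analogy to related Ti–BINOL additions and should be confirmed on the lactone. Claisen opening of the lactone gives the acyclic enol ether tert-butyl (6E,9S)-9-(3,4-dimethoxyphenyl)-2-geranyl-9-hydroxy-7-methoxy-3,5-dioxonon-6-enoate F3. In F3 the future C4 carbonyl is masked, so pyranone and aldol side paths are blocked. Pyridinium p-toluenesulfonate in wet toluene at 40 °C closes ring C with loss of methanol, and the fallback comes back to the route at 9. The main concern here is base-induced eliminative opening of the lactone.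

Step 2 is third. γ-Acylation of the hindered dianion can stall through proton exchange or give O-acylation. The fallback sets out from 3 and replaces the dianion by a neutral silyl dienol ether. Me3SiCl/Et3N gives the enol ether tert-butyl (4E)-5,9-dimethyl-2-[1-(trimethylsilyloxy)ethylidene]deca-4,8-dienoate F4. LiN(iPr)2 then Me3SiCl (THF, −78 °C) gives 1-tert-butoxy-2-geranyl-1,3-bis(trimethylsilyloxy)buta-1,3-diene F5. Mukaiyama-type γ-acylation of F5 with acetyl chloride (CH2Cl2, −78 → 20 °C, aqueous work-up) comes back to the route at 5.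

**Further compounds**
F1 | step 5 | 4-[(2S)-2-(3,4-dimethoxyphenyl)-4-oxo-3,4-dihydro-2H-pyran-6-yl]-2-[(2E)-3,7-dimethylocta-2,6-dien-1-yl]-3-oxobutanoic acid | COc1ccc([C@@H]2CC(=O)C=C(CC(=O)C(C/C=C(\C)CCC=C(C)C)C(=O)O)O2)cc1OC
F2 | step 4 | (6S)-6-(3,4-dimethoxyphenyl)-4-methoxy-5,6-dihydro-2H-pyran-2-one | COC1=CC(=O)O[C@@H](C1)c2ccc(OC)c(OC)c2
F3 | step 4 | tert-butyl (6E,9S)-9-(3,4-dimethoxyphenyl)-2-[(2E)-3,7-dimethylocta-2,6-dien-1-yl]-9-hydroxy-7-methoxy-3,5-dioxonon-6-enoate | CC(C)(C)OC(=O)C(C/C=C(\C)CCC=C(C)C)C(=O)CC(=O)/C=C(/OC)C[C@H](O)c1ccc(OC)c(OC)c1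
F4 | step 2 | tert-butyl (4E)-5,9-dimethyl-2-[1-(trimethylsilyloxy)ethylidene]deca-4,8-dienoate | CC(O[Si](C)(C)C)=C(C/C=C(\C)CCC=C(C)C)C(=O)OC(C)(C)C
F5 | step 2 | 1-tert-butoxy-2-[(2E)-3,7-dimethylocta-2,6-dien-1-yl]-1,3-bis(trimethylsilyloxy)buta-1,3-diene | C=C(O[Si](C)(C)C)C(C/C=C(\C)CCC=C(C)C)=C(OC(C)(C)C)O[Si](C)(C)C
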